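(The data were computed with made-up constants; the scatter is artificial.)

- I had no constants for the steps, so I reckoned in fractions of the charges, from the two earlier runs.

| flask | X | G | Z | remark | time |
|---|---|---|---|---|---|
| elm | 0.65 M | 0.645 M | 0.43 M | run made earlier |  |
| cedar | 0.43 M | 0.32 M | 0.43 M | run made earlier |  |
| beta | 0.43 M | 0.645 M | 0.430 M |  | 1.5 h |
| epsilon | 0.43 M | 0.645 M | 0.560 M |  | 1.5 h |

| run | time / min | D / % | E / % | Q / % | X / % |
|---|---|---|---|---|---|
| elm | 1.33 | 2 | 0 | 1 | 99 |
| elm | 2.50 | 0 | 0 | 5 | 96 |
| elm | 5.00 | 1 | 3 | 5 | 92 |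
| elm | 10.0 | 2 | 0 | 16 | 83 |
| elm | 20.0 | 0 | 1 | 37 | 63 |
| cedar | 1.50 | 2 | 0 | 2 | 99 |
| cedar | 5.00 | 0 | 2 | 8 | 89 |
| cedar | 8.00 | 0 | 0 | 19 | 80 |
| cedar | 12.0 | 0 | 0 | 29 | 70 |
| cedar | 20.0 | 1 | 0 | 50 | 48 |

(each reading ± 2 percentage points)

- percentages count the X that a species holds: one D counts as two
- solid, in amounts per volume of the solution: Z
- steps thought possible: X + E -> D; Z <-> L; L + G -> J; X + L -> Q; Q + J -> E
- at the start none of Z is in solution

- which of these there is most of at the end, counted by the X in it, beta (E / X / D / Q)
- which of these there is most of at the end, counted by the X in it, epsilon (E / X / D / Q)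
- amount of the one of these that there is most of at the end, in percent of the X charged, beta
- amount of the one of these that there is most of at the end, in percent of the X charged, epsilon

- By 20.0 min the elm flask had lost X equal to 55.9% of its Z charge and the cedar flask 52.0%, although cedar held less X and half the G. These losses stood close, so I read the dissolving of Z as the rate-limiting step, with X taking up the dissolved L as Q.
- For epsilon 1.30 is the cover, Z charged over X charged; for beta it is 1.00. Each Q takes one L, and L comes from Z, so Q, as a fraction of the X charged, cannot pass the cover.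
- Beta has no surplus, so I put its Q at or under 100%, lower by whatever L goes to G.
- Epsilon has two extremes. Both take X to get its L first. If the surplus then never reaches Q, Q stands at 100%. If the whole surplus of 30.0% goes through J and turns Q into E, Q stands at 70.0%.
- Carried on in a straight line, cedar's readings put the X charge used in about 38.5 min, less than 1.5 h. I took the surplus to have the rest of the time, at a rate I could not read from the two runs. I committed to Q as the largest in both flasks, with epsilon's Q between the two extremes.
- The forecast gave Q for beta at 85% (72% to 97%) and Q for epsilon at 75% (64% to 93%), “depending on an unknown rate”. Its low end for epsilon lay under my second extreme.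
- The flasks gave Q at 88.5% in beta and Q at 93.9% in epsilon, so the forecast for epsilon stood 19 percentage points low.

    X + E → D (k = 0.00270 M⁻¹ s⁻¹)
    Z ⇌ L, rate k2*(cs2 - [L]) while solid is left; crystals form when [L] > cs2 (solubility = 0.410 M, k = 5.49 × 10⁻⁴ s⁻¹)
    L + G → J (k = 6.11 × 10⁻⁴ M⁻¹ s⁻¹)
    X + L → Q (k = 0.0255 M⁻¹ s⁻¹)
    Q + J → E (k = 3.07 × 10⁻⁴ M⁻¹ s⁻¹)

- In epsilon at 1.50 h, J was still being made 1.21 times as fast as it was used, each step taken net, and E held 5.70% against a surplus of 30.0%. Left until 15.0 h, epsilon held E at 30.0% and Q at 69.7%, the second extreme.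
- With 1.7 M of X, the epsilon flask has a cover of 32.9%, which caps Q there. The computed flask gave Q 32.4%, with X the largest at 67.3%.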